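The flavone is disconnected at the C4–C4a bond of the pyranone (ring C). A single intramolecular Friedel–Crafts acylation of a β-aryloxyacrylic acid forges this bond, closes ring C and delivers the complete, fully oxygenated flavone skeleton. The step exploits ring-A carbon C4a, which is ortho to O1 and to the C5 oxygen and para to the C7 methoxyl, while the other position ortho to O1 (C8) is blocked by its methoxyl. The substrate is the (E)-3-aryloxy-3-aryl-2-methoxyacrylic acid 19, in which the C5 and C5′ hydroxyls are masked as benzyl ethers; it is assembled from an A-ring phenol and a B-ring enol triflate, and one hydrogenolysis finishes the synthesis.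

Key step: step 11

Remarks on the chemistry:
- The target has no stereocentre and no stereogenic double bond, so there is no enantiomer to select. The only stereochemical element on the way is the alkene geometry of compounds 16–20, drawn E (carboxyl cis to the oxygen leaving group or aryloxy group). Either geometry should serve, because step 11 is expected to equilibrate it.
- 3-Bromo-4,5-dimethoxybenzaldehyde (5-bromoveratraldehyde), methyl 2,5-dihydroxybenzoate and methyl methoxyacetate are taken as purchased materials.

Step 1
Reactants: 1 3-bromo-4,5-dimethoxybenzaldehyde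
Product: 3 3-bromo-4,5-dimethoxyphenol, via aryl formate 2 (not isolated)
Conditions: mCPBA, CH2Cl2, rt; then K2CO3 (cat.), MeOH, rt
Reagents that add atoms: mCPBA, O=C(OO)c1cccc(Cl)c1
Why: Baeyer–Villiger (Dakin-type) oxidation in which the aryl group, activated by its para-methoxyl, migrates in preference to hydride, and the labile aryl formate is then cleaved by base-catalysed methanolysis.

Step 2
Reactants: 3 3-bromo-4,5-dimethoxyphenol
Product: 4 5-(benzyloxy)-1-bromo-2,3-dimethoxybenzene
Conditions: BnBr, K2CO3, DMF, rt
Reagents that add atoms: benzyl bromide, BrCc1ccccc1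
Why: Williamson ether synthesis (SN2 of the phenoxide on benzyl bromide), to which the aryl bromide and methyl ethers are inert.

Step 3
Reactants: 4 5-(benzyloxy)-1-bromo-2,3-dimethoxybenzene
Product: 7 5-(benzyloxy)-2,3-dimethoxyphenol, via aryllithium 5 (not isolated), via dimethyl arylboronate 6 (not isolated)
Conditions: n-BuLi, THF, −78 °C; B(OMe)3, −78 °C → rt; then AcOH, 30% H2O2, 0 °C → rt
Reagents that add atoms: n-butyllithium, [Li]CCCC (lithium of 5); trimethyl borate, COB(OC)OC (boron and methoxyls of 6); hydrogen peroxide, OO (phenol oxygen of 7)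
Why: Bromine–lithium exchange at −78 °C is faster than any attack on the benzyl ether and gives an ortho-methoxy-stabilised aryllithium, which is borylated and then oxidised with 1,2-migration of aryl from boron to oxygen (arylboronate oxidation), so that C–Br becomes C–OH at the same carbon.

Step 4
Reactants: 8 methyl 2,5-dihydroxybenzoate
Product: 9 methyl 5-(benzyloxy)-2-hydroxybenzoate
Conditions: BnBr (1.05 equiv), K2CO3, acetone, reflux
Reagents that add atoms: benzyl bromide, BrCc1ccccc1
Why: Williamson ether synthesis that should be selective for the 5-OH, because the 2-OH is held in a hydrogen bond to the ester carbonyl and is the poorer nucleophile when only one equivalent of halide is offered.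

Step 5
Reactants: 9 methyl 5-(benzyloxy)-2-hydroxybenzoate
Product: 10 methyl 5-(benzyloxy)-2-methoxybenzoate
Conditions: MeI, K2CO3, DMF, 50 °C
Reagents that add atoms: iodomethane, CI
Why: Williamson methylation of the remaining chelated salicylate hydroxyl, driven by a polar aprotic solvent, mild heating and the small, reactive electrophile.

Step 6
Reactants: 10 methyl 5-(benzyloxy)-2-methoxybenzoate
Product: 11 5-(benzyloxy)-2-methoxybenzoic acid
Conditions: LiOH·H2O, THF/MeOH/H2O, 50 °C; then 1 M HCl
Reagents that add atoms: lithium hydroxide, [Li+].[OH-] (oxygen of the carboxyl OH)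
Why: Ordinary saponification (acyl–oxygen ester hydrolysis), which leaves the benzyl and methyl ethers untouched.

Step 7
Reactants: 11 5-(benzyloxy)-2-methoxybenzoic acid; 12 methyl methoxyacetate
Product: 15 methyl 3-[5-(benzyloxy)-2-methoxyphenyl]-2-methoxy-3-oxopropanoate (racemic at C2), via aroyl chloride 13 (not isolated), via lithium enolate 14 (not isolated)
Conditions: (COCl)2, DMF (cat.), CH2Cl2, 0 °C → rt, evaporate; separately 12 (2.2 equiv), LDA (2.2 equiv), THF, −78 °C; add 13, −78 °C; 1 M HCl quench
Reagents that add atoms: oxalyl chloride, O=C(Cl)C(=O)Cl (chlorine of 13); lithium diisopropylamide, CC(C)N([Li])C(C)C (lithium of 14)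
Why: Crossed Claisen-type C-acylation of a preformed lithium ester enolate by an aroyl chloride, run with two equivalents of enolate because the more acidic β-keto ester consumes one (which also blocks a second acylation); the C2 stereocentre forms racemic and is erased in step 8.

Step 8
Reactants: 15 methyl 3-[5-(benzyloxy)-2-methoxyphenyl]-2-methoxy-3-oxopropanoate
Product: 17 methyl (E)-3-[5-(benzyloxy)-2-methoxyphenyl]-2-methoxy-3-{[(trifluoromethyl)sulfonyl]oxy}acrylate, via sodium enolate 16 (not isolated)
Conditions: NaH, THF, 0 °C; PhNTf2, 0 °C → rt; cold dilute HCl wash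
Reagents that add atoms: sodium hydride, [Na+].[H-] (sodium of 16); N-phenylbis(trifluoromethanesulfonimide), O=S(=O)(N(c1ccccc1)S(=O)(=O)C(F)(F)F)C(F)(F)F (triflyl group of 17)
Why: O-sulfonylation of a β-keto ester enolate (enol triflate formation), in which the chelated sodium enolate should place the triflate cis to the ester (E), although the geometry is not critical for what follows.

Step 9
Reactants: 17 methyl (E)-3-[5-(benzyloxy)-2-methoxyphenyl]-2-methoxy-3-{[(trifluoromethyl)sulfonyl]oxy}acrylate; 7 5-(benzyloxy)-2,3-dimethoxyphenol
Product: 18 methyl (E)-3-[5-(benzyloxy)-2,3-dimethoxyphenoxy]-3-[5-(benzyloxy)-2-methoxyphenyl]-2-methoxyacrylate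
Conditions: Cs2CO3, DMF, 0 °C → rt
Reagents that add atoms: none
Why: Addition–elimination (nucleophilic vinylic substitution): the phenoxide adds to the β-carbon, which is activated by the ester and the triflate, and the resulting ester enolate expels triflate, as in the classical union of phenoxides with β-halo- or β-sulfonyloxy-acrylates.

Step 10
Reactants: 18 methyl (E)-3-[5-(benzyloxy)-2,3-dimethoxyphenoxy]-3-[5-(benzyloxy)-2-methoxyphenyl]-2-methoxyacrylate
Product: 19 (E)-3-[5-(benzyloxy)-2,3-dimethoxyphenoxy]-3-[5-(benzyloxy)-2-methoxyphenyl]-2-methoxyacrylic acid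
Conditions: LiOH·H2O, THF/MeOH/H2O, 40 °C; then 1 M HCl, 0 °C, to pH 3
Reagents that add atoms: lithium hydroxide, [Li+].[OH-] (oxygen of the carboxyl OH)
Why: Saponification of the methyl ester, after which the carboxylate resists further nucleophilic attack and is reprotonated cold so that the aryl enol ether is not hydrolysed.

Step 11
Reactants: 19 (E)-3-[5-(benzyloxy)-2,3-dimethoxyphenoxy]-3-[5-(benzyloxy)-2-methoxyphenyl]-2-methoxyacrylic acid
Product: 21 5-(benzyloxy)-2-[5-(benzyloxy)-2-methoxyphenyl]-3,7,8-trimethoxy-4H-chromen-4-one, via mixed anhydride 20 (not isolated)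
Conditions: TFAA (3 equiv), CH2Cl2, 0 °C → rt
Reagents that add atoms: trifluoroacetic anhydride, O=C(OC(=O)C(F)(F)F)C(F)(F)F (trifluoroacetyl group of 20 only; nothing remains in 21)
Why: TFAA converts the acid into mixed anhydride 20, whose acyl carbon (an acylium equivalent stabilised by the β-aryloxy oxygen) attacks the A-ring carbon between the aryloxy oxygen and the benzyloxy group (the future C4a) in an intramolecular electrophilic aromatic substitution, and loss of a proton and trifluoroacetate gives the pyranone. The closest known reaction type is the acid-mediated cyclodehydration of β-aryloxycinnamic and β-aryloxyacrylic acids to flavones and chromones (intramolecular Friedel–Crafts acylation). Ring C closes as a six-membered ring, exo with respect to the acyl C=O and endo with respect to the arene C4a–C8a bond, without strain because the E alkene already holds the carboxyl and aryloxy groups cis. No stereocentre is created, and a Z isomer should equilibrate under the acidic conditions through the oxygen-stabilised cation of the push–pull alkene, so both geometries should converge on 21. Regioselectivity is secured by the substrate: the attacked carbon is activated by three oxygen donors (ortho O1, ortho C5–OBn, para C7–OMe), the other carbon ortho to O1 carries the C8 methoxyl, C6 is out of reach of the tether, and closure onto the singly activated B ring would need the Z geometry and a five-membered indenone ring. The conditions are mild and non-nucleophilic, so the benzyl and methyl ethers should survive.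

Step 12
Reactants: 21 5-(benzyloxy)-2-[5-(benzyloxy)-2-methoxyphenyl]-3,7,8-trimethoxy-4H-chromen-4-one
Product: 22 5-hydroxy-2-(5-hydroxy-2-methoxyphenyl)-3,7,8-trimethoxy-4H-chromen-4-one (5,5′-dihydroxy-3,7,8,2′-tetramethoxyflavone)
Conditions: H2 (1 atm), 10% Pd/C, EtOAc/MeOH, rt
Reagents that add atoms: none
Why: Catalytic hydrogenolysis cleaves both aryl benzyl ethers, while the tetrasubstituted vinylogous-ester C2=C3 bond and the aryl methyl ethers of the flavone should not be reduced at 1 atm and room temperature.

Compound list
1 | 3-bromo-4,5-dimethoxybenzaldehyde (5-bromoveratraldehyde) | COc1cc(C=O)cc(Br)c1OC | starting material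
2 | 3-bromo-4,5-dimethoxyphenyl formate | COc1cc(OC=O)cc(Br)c1OC | intermediate (not isolated)
3 | 3-bromo-4,5-dimethoxyphenol | COc1cc(O)cc(Br)c1OC | intermediate
4 | 5-(benzyloxy)-1-bromo-2,3-dimethoxybenzene | COc1cc(OCc2ccccc2)cc(Br)c1OC | intermediate
5 | [5-(benzyloxy)-2,3-dimethoxyphenyl]lithium | COc1cc(OCc2ccccc2)cc([Li])c1OC | intermediate (not isolated)
6 | dimethyl [5-(benzyloxy)-2,3-dimethoxyphenyl]boronate | COB(OC)c1cc(OCc2ccccc2)cc(OC)c1OC | intermediate (not isolated)
7 | 5-(benzyloxy)-2,3-dimethoxyphenol | COc1cc(OCc2ccccc2)cc(O)c1OC | intermediate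
8 | methyl 2,5-dihydroxybenzoate | COC(=O)c1cc(O)ccc1O | starting material
9 | methyl 5-(benzyloxy)-2-hydroxybenzoate | COC(=O)c1cc(OCc2ccccc2)ccc1O | intermediate
10 | methyl 5-(benzyloxy)-2-methoxybenzoate | COC(=O)c1cc(OCc2ccccc2)ccc1OC | intermediate
11 | 5-(benzyloxy)-2-methoxybenzoic acid | COc1ccc(OCc2ccccc2)cc1C(=O)O | intermediate
12 | methyl methoxyacetate | COCC(=O)OC | starting material
13 | 5-(benzyloxy)-2-methoxybenzoyl chloride | COc1ccc(OCc2ccccc2)cc1C(=O)Cl | intermediate (not isolated)
14 | lithium enolate of methyl methoxyacetate (lithium 1,2-dimethoxyethenolate, chelated geometry drawn) | CO/C=C(\O[Li])OC | intermediate (not isolated)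
15 | methyl 3-[5-(benzyloxy)-2-methoxyphenyl]-2-methoxy-3-oxopropanoate (racemic at C2) | COC(=O)C(OC)C(=O)c1cc(OCc2ccccc2)ccc1OC | intermediate
16 | sodium (E)-enolate of 15 | CO/C(C(=O)OC)=C(/O[Na])c1cc(OCc2ccccc2)ccc1OC | intermediate (not isolated)
17 | methyl (E)-3-[5-(benzyloxy)-2-methoxyphenyl]-2-methoxy-3-{[(trifluoromethyl)sulfonyl]oxy}acrylate | CO/C(C(=O)OC)=C(/OS(=O)(=O)C(F)(F)F)c1cc(OCc2ccccc2)ccc1OC | intermediate
18 | methyl (E)-3-[5-(benzyloxy)-2,3-dimethoxyphenoxy]-3-[5-(benzyloxy)-2-methoxyphenyl]-2-methoxyacrylate | CO/C(C(=O)OC)=C(/Oc1cc(OCc2ccccc2)cc(OC)c1OC)c1cc(OCc2ccccc2)ccc1OC | intermediate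
19 | (E)-3-[5-(benzyloxy)-2,3-dimethoxyphenoxy]-3-[5-(benzyloxy)-2-methoxyphenyl]-2-methoxyacrylic acid | CO/C(C(=O)O)=C(/Oc1cc(OCc2ccccc2)cc(OC)c1OC)c1cc(OCc2ccccc2)ccc1OC | intermediate (key-step precursor)
20 | (E)-3-[5-(benzyloxy)-2,3-dimethoxyphenoxy]-3-[5-(benzyloxy)-2-methoxyphenyl]-2-methoxyacrylic trifluoroacetic anhydride | CO/C(C(=O)OC(=O)C(F)(F)F)=C(/Oc1cc(OCc2ccccc2)cc(OC)c1OC)c1cc(OCc2ccccc2)ccc1OC | intermediate (not isolated)
21 | 5-(benzyloxy)-2-[5-(benzyloxy)-2-methoxyphenyl]-3,7,8-trimethoxy-4H-chromen-4-one | COc1ccc(OCc2ccccc2)cc1-c1oc2c(OC)c(OC)cc(OCc3ccccc3)c2c(=O)c1OC | intermediate (key-step product)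
22 | 5-hydroxy-2-(5-hydroxy-2-methoxyphenyl)-3,7,8-trimethoxy-4H-chromen-4-one (5,5′-dihydroxy-3,7,8,2′-tetramethoxyflavone) | COc1ccc(O)cc1-c1oc2c(OC)c(OC)cc(O)c2c(=O)c1OC | target

Total step count: 12 (steps 1–3 make the A-ring phenol 7; steps 4–8 make the B-ring enol triflate 17; steps 9–12 join them and finish).
Longest linear sequence: 9 steps (steps 4–12, from methyl 2,5-dihydroxybenzoate 8 to target 22).

Steps most likely to fail, riskiest first:

1. Step 9 (joining the two halves). The phenoxide may attack the sulfur of the triflate instead of the crowded, tetrasubstituted β-carbon. That would transfer the triflyl group to the phenol and return the keto ester enolate. The fallback sets out from keto ester 15 and replaces the sulfonate by a leaving group that offers no second electrophilic site. Vilsmeier-type chlorination of 15 ((COCl)2, DMF, CH2Cl2) should give the β-chloroacrylate methyl (E)-3-[5-(benzyloxy)-2-methoxyphenyl]-3-chloro-2-methoxyacrylate F1 (either alkene isomer serves). Heating F1 with phenol 7 and Cs2CO3 in DMF at 60–80 °C should then displace chloride by addition–elimination, the classical way of joining a phenoxide to a β-chlorocinnamate. The fallback rejoins the route at 18.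

2. Step 11 (key ring closure). The mixed anhydride may ionise too slowly for the donor-stabilised acyl group. Trifluoroacetyl transfer to the electron-rich rings, or slow acidolysis of a benzyl ether, could then overtake cyclisation. The fallback sets out from acid 19 and separates activation from ring closure. Under neutral conditions with 1-chloro-N,N,2-trimethylprop-1-en-1-amine in CH2Cl2, 19 should give the acid chloride (E)-3-[5-(benzyloxy)-2,3-dimethoxyphenoxy]-3-[5-(benzyloxy)-2-methoxyphenyl]-2-methoxyacryloyl chloride F2. A Lewis acid (SnCl4, CH2Cl2, −78 °C) should then close the ring in a conventional Friedel–Crafts acylation in the absence of trifluoroacetic acid. The fallback rejoins the route at 21.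

3. Step 10 (ester cleavage). Hydroxide may add to the β-carbon of the vinylogous carbonate and expel the A-ring phenoxide faster than it attacks the hindered ester carbonyl. The fallback sets out from ester 18 and cleaves the ester at the alkyl–oxygen bond instead. SN2 demethylation with LiI in refluxing EtOAc, followed by cold acidification, puts no nucleophile on the carbonyl or the β-carbon and should give 19 directly. This fallback makes no new compound (F0).

Further compounds
F1 | step 9 | methyl (E)-3-[5-(benzyloxy)-2-methoxyphenyl]-3-chloro-2-methoxyacrylate | CO/C(C(=O)OC)=C(/Cl)c1cc(OCc2ccccc2)ccc1OC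
F2 | step 11 | (E)-3-[5-(benzyloxy)-2,3-dimethoxyphenoxy]-3-[5-(benzyloxy)-2-methoxyphenyl]-2-methoxyacryloyl chloride | CO/C(C(=O)Cl)=C(/Oc1cc(OCc2ccccc2)cc(OC)c1OC)c1cc(OCc2ccccc2)ccc1OC
F0 | step 10 | none | none
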